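At 50 min each flask gives one reading of target, and we want that number before we take it.

| flask | starting material | protic impurity | free catalyst | added ligand | remark | time |
|---|---|---|---|---|---|---|
| blue | 0.22 M | 0.014 M | 0.13 mol% | 0.94 mM | run made earlier |  |
| violet | 0.22 M | 0.17 M | 0.13 mol% | 0.94 mM | run made earlier |  |
| spring | 0.22 M | 0.0120 M | 0.13 mol% | 0.94 mM |  | 50 min |
| dusk | 0.22 M | 0.0800 M | 0.13 mol% | 0.94 mM |  | 50 min |
| dawn | 0.22 M | 0.0440 M | 0.13 mol% | 0.94 mM |  | 50 min |
| noon | 0.22 M | 0.0200 M | 0.13 mol% | 0.94 mM |  | 50 min |
| midnight | 0.22 M | 0.0300 M | 0.13 mol% | 0.94 mM |  | 50 min |
| summer | 0.22 M | 0.120 M | 0.13 mol% | 0.94 mM |  | 50 min |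

| run | time / min | target / % |
|---|---|---|
| blue | 3.00 | 29 |
| blue | 10.0 | 67 |
| blue | 20.0 | 86 |
| blue | 25.0 | 90 |
| blue | 40.0 | 93 |
| blue | 50.0 | 93 |
| violet | 8.00 | 27 |
| violet | 15.0 | 31 |
| violet | 25.0 | 33 |
| violet | 30.0 | 28 |
| violet | 40.0 | 28 |
| violet | 50.0 | 31 |

(readings scatter by 1.5 percentage points)
* the flasks put in order of amount of target, in percent of the starting material charged, best first, at 50 min (spring / dusk / dawn / noon / midnight / summer)
* the amount of target, in percent of the starting material charged of the flask you put first, at 50 min
* the amount of target, in percent of the starting material charged of the flask you put last, at 50 min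

The blue run climbs to a plateau along one exponential, so the readings give a rate constant k for the catalyst's route to target:

k = ln(y_end/(y_end − y))/t = 0.127 min⁻¹

The violet run levels at a mean of 30.2%, which is 0.0664 M of target. We take the rest of the starting material as lost to the impurity, mole for mole. Both routes consume starting material, so they race, and the impurity left after c(target) has formed is c(impurity)·exp(−s·c(target)). Here s, the race constant (a selectivity factor per unit of impurity), is the quench rate over the target rate per molar of impurity. Read from violet:

s = ln(c(impurity)/(c(impurity) − lost))/c(target) = 35.2 M⁻¹

Our ladder of times, from fastest to slowest: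

quench of starting material, summer: 1.86 min
target route: 7.85 min
quench, spring: 18.6 min
reading: 50 min

In summer the quench is faster than the target route, so quenching leads at the start. In spring it is slower, and target leads from the start. The reading comes later than the target route's time, so we expect the flasks to have stopped by then. Our reckoning is therefore:

c(target) ≈ c(start) − c(impurity)·(1 − exp(−s·(c(start) − c(impurity))))

This gives 94.5% for spring and 47.1% for summer.

The forecast gives spring > noon > midnight > dawn > dusk > summer, with top 95% (92.5% to 97%) and low 37% (32% to 46%), reading the runs as “catalyst death driven by the impurity”. Our summer value lies above its low figure.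

The flasks give spring > noon > midnight > dawn > dusk > summer, with spring at 93.0% and summer at 46.6%.

    catalyst intermediate → free catalyst + target (k = 2000 min⁻¹)
    starting material + protic impurity → quenched substrate (k = 4.00 M⁻¹ min⁻¹)
    starting material + free catalyst → catalyst intermediate (k = 700 M⁻¹ min⁻¹)
    target → over-reaction product (k = 3.60 × 10⁻⁴ min⁻¹)
    free catalyst + added ligand ⇌ idle complex, settled at all times (K = 690 M⁻¹)

For spring, with the charges held as if they never ran down, starting material has a half-life of 3.5 min by the catalyst route, shorter than the 14 min by quenching. At 50.0 min summer holds 52.6% quenched substrate against 5.45% in spring, while free catalyst stands at 63.4% of the catalyst charged in summer and 63.4% in spring. With s, summer's target leaves 2.72% of the impurity charged, and summer holds 3.53% of it.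

Take the neighbour, spring with 0.055 M of starting material, a quarter of the charge, with the catalyst loading following and the impurity held. There k becomes 0.0319 min⁻¹ and s becomes 141 M⁻¹, so we reckon 20.3% of starting material left and, counting the whole impurity as quenched, 57.9% target, after which s leaves 1.14% of the impurity charged. This neighbour gives 61.8% target, with 15.9% of starting material and 1.1% of the impurity left.

Readings and results are calculated for an exercise; the scatter is artificial.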